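The grey run shows how E leaves once the feed of J is over: it falls from 51.0 % at 1.50 min to 36.6 % at 3.00 min, and at that last reading E and G together make 97.9 %. We read this tail as pseudo-first-order in E, with a constant of 0.221 min⁻¹. The green run has one reading after its feed, so we read it from 25.0 s to 40.0 s, across the end of the feed at 30 s, and take the 1.98 min⁻¹ this gives as its tail constant.

| flask | E | D | J | temperature | remark | time |
|---|---|---|---|---|---|---|
| grey | 0.050 M | 0.075 M | 0.10 M (fed, over 30 s) | −8 °C | run made earlier |  |
| green | 0.050 M | 0.11 M | 0.10 M (fed, over 30 s) | 20 °C | run made earlier |  |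
| autumn | 0.050 M | 0.150 M | 0.100 M (fed, over 30 s) |  | at −20 °C until 30 s, from then on at 30 °C | 5.0 min |
| midnight | 0.050 M | 0.150 M | 0.100 M (fed, over 30 s) |  | at −20 °C throughout | 5.0 min |

grey run (percent of the E charged)

| time / min | G / % | E / % |
|---|---|---|
| 0.167 | 5.8 | 92.3 |
| 0.500 | 28.1 | 74.5 |
| 0.667 | 33.2 | 66.3 |
| 1.00 | 43.0 | 57.1 |
| 1.50 | 52.1 | 51.0 |
| 2.00 | 53.7 | 44.9 |
| 3.00 | 61.3 | 36.6 |

green run (percent of the E charged)

| time / s | G / % | E / % |
|---|---|---|
| 10.0 | 22.6 | 75.7 |
| 12.0 | 30.3 | 71.7 |
| 15.0 | 37.5 | 62.0 |
| 25.0 | 59.7 | 41.3 |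
| 40.0 | 74.7 | 25.2 |

(standard deviation of a reading: 1 percentage point)

- the numbers in the tables scatter with a standard deviation of 1 percentage point

- the flask that ends with the higher amount of G, in percent of the E charged, or "neither" when 2 percentage points or less lies between them (autumn / midnight / neither)
- final G, as a percentage of the E charged, in autumn
- final G, as a percentage of the E charged, in midnight

Autumn and midnight share one recipe at −20 °C up to 30 s, when the feed ends, so what separates them happens in the remaining 4.50 min. Two times therefore matter: the tail half-life of E at −20 °C and at 30 °C, each held against that remainder. We assume the constant is proportional to charged D, which the two runs cannot test, since their temperatures differ too. Divided by D, they give an apparent activation energy of 41.7 kJ mol⁻¹. With 0.150 M of D, we reckon midnight's tail half-life at 3.84 min, and the warm tail half-life of E at charged D at 0.146 min, a ratio of 26.3. Taking grey's 74.5 % of E at the end of its feed as a stand-in for the start of the remainder in both flasks, we reckon G at 66.9 % in midnight and >99.9 % in autumn.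

The forecast, which supposes that “J generates an active species that partly dies”, names autumn, with 92 % there and 77 % in midnight, so it differs from ours, lower on autumn and higher on midnight.

The flasks give 99.3 % in autumn and 74.8 % in midnight, so autumn ends higher.

    X + D ⇌ L, settled at all times (K = 53000 M⁻¹, ΔH = −15.0 kJ mol⁻¹)
    Q + X ⇌ J, settled at all times (K = 1.10 × 10⁵ M⁻¹, ΔH = −27.0 kJ mol⁻¹)
    2 Q → Z (k = 0.0640 M⁻¹ s⁻¹, Ea = 44.0 kJ mol⁻¹)
    E + Q → X + G (k = 0.260 M⁻¹ s⁻¹, Ea = 38.0 kJ mol⁻¹)
    (constants at −20 °C)

G in autumn has nearly come to rest: it reaches >99.9 % at 50.0 min. G in midnight has not: by that time it climbs to 98.7 % and E there falls from 25.2 % to 1.31 %. At the end of autumn, the half-life of E by the step from E and Q to X and G is 1.5 min, ten times our warm value. Scaled by the 8.9 % of the charged D still there, unbound, our value becomes 1.64 min.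

A neighbour of autumn with 0.085 M of E has the same charged D, hence the same 0.146 min, but its 0.795 % of unbound D at 5.00 min stretches that to 18.4 min, longer than the remainder. That flask ends with 17.7 % of E and 82.3 % of G.

All runs were computed for an exercise, and the scatter is random.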